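If X per litre had followed the charge of solid L, the violet run, with twice the L of the amber run, had to lead it. It did not: at 3.00 h amber held 0.106 M of X and violet 0.105 M. So I reckoned in molar, not in percent.

all flasks: G 150 mM (held)
- amber: L 0.94 M; run made earlier
- violet: L 2.1 M; run made earlier
- flask: L 1.4 M; time 2.5 h

| run | time / h | L / % | X / % | D / % |
|---|---|---|---|---|
| amber | 0.250 | 97.7 | 0.1 | 1.4 |
| amber | 0.500 | 96.7 | 1.1 | 2.0 |
| amber | 1.33 | 92.1 | 3.9 | 3.0 |
| amber | 3.00 | 84.5 | 11.3 | 2.8 |
| violet | 0.833 | 97.7 | 0.6 | 1.1 |
| violet | 1.50 | 96.2 | 2.8 | 1.0 |
| violet | 2.50 | 94.3 | 4.3 | 0.9 |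
| violet | 3.00 | 92.9 | 5.0 | 1.0 |

(standard deviation of a reading: 0.3 percentage points)

- as a solid, counted per litre of solution: L
- at the start none of E is dissolved
- the numbers in the tables scatter by 0.3 percentage points (one standard deviation)
- what may be going on: D <-> Z; E + Z -> X; X -> J; G <-> E; L <-> D
- at the start none of L is in solution
- what has only dissolved of L counts as not reacted
- D means what is dissolved; the solid is not counted in it
- the reaction counts as stopped when no species that holds the L changes by six tenths of a point or more over the second half of the time

- at 2.5 h, what has stopped the reaction, if anything has (for what has run out or reacted, a solid counts together with what of it has only dissolved) (it is still moving / forward and back rates have come level / all of L has reacted)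
- part of the L that has turned into other species by 2.5 h (what has only dissolved does not count)
- X at 2.5 h, in percent of the L charged
- D at 2.5 h, in percent of the L charged

A rate constant multiplies concentrations, and solid L has none in solution; it feeds dissolved D. The scheme on offer has D pass to Z, and Z meet E, which comes from the held gas G, to give X. In amber, D stood at 0.0282 M at 1.33 h and 0.0263 M at 3.00 h, level within the scatter. I took that level as reached. If Z and E stood level with D, X had to form at a constant rate, zero order in L, so that was my working assumption.

From its second reading to its last, amber gained X at 0.0384 M/h. Violet gained it at 0.0426 M/h. Their mean I called the held rate s, 0.0405 M/h, the X made per litre each hour while solid L stands by. Back along that line, the readings at 3.00 h gave a lag of 0.392 h, a reading; amber's D was still rising over that stretch. For the flask with 1.4 M of L, s gave 0.0854 M of X at 2.5 h, which is 6.10% of the L charged.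

The forecast, calling the rate “essentially zero order in solid L”, said it is still moving, with conv 7.2%, X 6.1% and D 1.6%.

What ran was this:

    D ⇌ Z (K = 0.350, k = 0.00230 /s)
    E + Z → X (k = 0.0100 /M/s)
    X → J (k = 5.70 × 10⁻⁷ /s)
    G ⇌ E, rate k4*(csat - [E]) (kL = 0.120 /s)
    L ⇌ D, rate k5*(cs5 - [D]) while solid is left; crystals form when [D] > cs5 (solubility = 0.0590 M, k = 3.80 × 10⁻⁴ /s)

The flask gave it is still moving, with conv 6.80%, X 6.22% and D 1.98%. Its X stood close to the 6.10% from s, and hardly any of it had gone on to J. J stood at 0.0136% at 2.50 h, and the half-life of X toward J alone, 14 d, is longer than the 2.5 h of the flask. I then read the same flask earlier, at 1.0 h. There s and the lag gave 1.76% of X, and the flask held 1.79%.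

The readings stem from a simulated flask from invented constants, noise included.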